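The constants used here come from no measurement; no experiment stands behind them.

**Time first.** I measured 12 min against the half-lives of the steps. In this flask the reagent binds the starting material to give the target and binds the second substrate to give the second product. It also sleeps as the dormant form, and the target turns into its isomer.

starting material 5.0 mM; reagent 10.0 mM; second substrate 5.00 mM; time 12 min

- why nothing more happens at 12 min, or that something still does (the reagent has run out first / all of the starting material has reacted / forward and back rates have come level / it is still moving)
- how much of the starting material has reacted by 12 min
- how much target there is at 12 min, in percent of the starting material charged

- the reaction counts as stopped when no species that holds the starting material changes by six tenths of a point or more over the second half of the time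
- run time (flask): 12 min

    starting material + reagent ⇌ target (K1 = 88 M⁻¹, k1 = 1.0 M⁻¹ s⁻¹)
    second substrate + reagent ⇌ second product (K2 = 110 M⁻¹, k2 = 1.7 M⁻¹ s⁻¹)
    reagent ⇌ dormant form (K3 = 2.0, k3 = 0.048 s⁻¹)
    target ⇌ isomer of the product (K4 = 0.22, k4 = 0.017 s⁻¹)

**The ladder.** I reckoned target and isomer level first, with a half-life of 0.123 min. Reagent and dormant form followed at 0.160 min. Next came the way back from the second product, 0.748 min, and the way back from the target, 1.02 min, the slowest rung. The time held 11.8 of those, so I reckoned a balance, not a rate.

**Free reagent.** From the reagent's rung on, I took the dormant form at twice the free reagent, so the dormant form was the reagent's resting state. Let r be the reagent neither bound nor dormant. The isomer raised the starting material's constant to Ka = 107 M⁻¹. Bound starting material, T (target plus isomer), was its charge times Ka·r over one plus Ka·r. The second product, U, followed likewise with its own constant. Then r was the reagent charge minus T and U, divided by one plus the dormant constant.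

**Going round.** With nothing bound, r was 3.33 mM, a third of the charge. That overstated the binding, so the next round gave 2.45 mM. That understated it, and the next gave 2.63 mM. One more gave the free reagent at balance, 2.59 mM. So T was 1.09 mM, which meant 21.8% conversion and 17.8% target. By the half-life of the slowest rung, I reckoned 0.364% of the charge still to go at half time, inside the stopping rule. My answer was: forward and back rates have come level.

**The forecast.** It gave forward and back rates have come level, 21.8% and 17.9%, saying “the flask has stopped at equilibrium”.

**The result.** This flask gave forward and back rates have come level, with 21.8% conversion and 17.9% target.

This flask kept 26% of its reagent, and my r was 25.9% of the charge. For the neighbour flask with 17 mM of reagent, I began again from no binding. After one round r was 4.40 mM, and after the next 4.59 mM. That meant 33.0% conversion. The neighbour flask gave 32.9%.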